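4 questions stand on this flask, and one number answers them.

| setting | blue | green | flask |
|---|---|---|---|
| starting material | 1 mM | 1 mM | 1.0 mM |
| second substrate | 0.50 equiv | 1 equiv | 0.500 equiv |
| free enzyme | 0.05 mol% | 0.05 mol% | 0.05 mol% |
| temperature | 25 °C | 31 °C | 25 °C |
| remark | the very flask that is asked about, followed so far | run made earlier |  |
| time |  |  | 25 min |

blue run (percent of the starting material charged)

| time / min | target / % | starting material / % |
|---|---|---|
| 0.833 | 49 | 49 |
| 2.50 | 49 | 49 |
| 4.00 | 53 | 52 |
| 6.00 | 50 | 53 |
| 10.0 | 49 | 46 |
| 12.0 | 49 | 52 |
| 15.0 | 50 | 50 |

green run (percent of the starting material charged)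

| time / s | target / % | starting material / % |
|---|---|---|
| 10.0 | 38 | 63 |
| 15.0 | 54 | 48 |
| 25.0 | 74 | 23 |
| 30.0 | 86 | 14 |
| 40.0 | 89 | 10 |
| 50.0 | 95 | 4 |
| 60.0 | 92 | 7 |

(scatter of a reading: 1.5 percentage points)

- north-east: at 25 min add second substrate, 100% of the amount charged, then wait 50 min
- south-east: change nothing and wait 50 min more
- south: at 25 min add free enzyme, 100% of the amount charged, then wait 50 min
- south-west: at 25 min raise the temperature by 10 K, then wait 50 min
- east: at 25 min take out 90% of the target then present, then wait 50 min

- target, in percent of the starting material first charged, at 25 min
- the remedy with the largest gain of target, or "none" below 2 percentage points (north-east / south-east / south / south-west / east / none)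
- target present, with what was taken out counted in, in percent of the starting material first charged, after south-east
- target present, with what was taken out counted in, in percent of the starting material first charged, after east

- target that was removed still counts
- additions bring no volume worth counting

Lay blue beside green, its nearest simulated neighbour. Green got 1 equiv of second substrate at 31 °C, and its target reads 95.0 of the charge at 50.0 s. Blue got 0.50 equiv at 25 °C, and its target reads 49.0 at 0.833 min and 50.0 at 15.0 min, with starting material reading 50.0. So blue stands flat with starting material still beside it, and more time is not what it lacks.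

First take time out of green: divide the target gained by the starting material lost between two readings.

gained / lost = 0.966

Within the scatter, each starting material lost gives one target. Now divide the target at the flat end by the second substrate charged, and call this the take per equivalent.

blue: 1.00

green: 0.950

Both readings lie near one, so treat the charge of second substrate as the roof on target. Blue reads lower than green at its flat end and was charged less second substrate, though the two runs also differ in temperature.

Now reckon this flask:

roof = take × charge = 0.500

Commit to that for 25 min. South-east, south, south-west and east add no second substrate, so expect the roof to stay put. North-east adds 100% of the charge, so expect a roof of 1.00, which makes it the remedy to choose.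

The forecast gave 50% now, north-east as best, 50% after south-east and 50% after east, on the reading that “this reagent is used up”.

The flask gives 50.0% at 25 min. The best remedy is north-east, with a gain of 49 percentage points, while south-east, south, south-west and east each gain 0 points. After south-east target stands at 50.0%, and after east at 50.0%, with what was taken out counted in.

    free enzyme → unfolded enzyme (k = 0.00680 s⁻¹, Ea = 209 kJ mol⁻¹)
    starting material + free enzyme ⇌ first complex (K = 8200 M⁻¹, k = 3.00 × 10⁷ M⁻¹ s⁻¹, Ea = 15.0 kJ mol⁻¹, ΔH = −35.0 kJ mol⁻¹)
    first complex ⇌ loaded enzyme + first product (K = 0.00140 M, k = 610 s⁻¹, Ea = 59.0 kJ mol⁻¹, ΔH = −26.0 kJ mol⁻¹)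
    second substrate + loaded enzyme ⇌ second complex (K = 4400 M⁻¹, k = 5.30 × 10⁷ M⁻¹ s⁻¹, Ea = 14.0 kJ mol⁻¹, ΔH = 9.00 kJ mol⁻¹)
    second complex → free enzyme + target (k = 72.0 s⁻¹, Ea = 52.0 kJ mol⁻¹)
    (constants at 25 °C)

In this flask second substrate, the limiting reagent, stands at 0% of its charge at 25.0 min, with starting material at 50.0%. Now carry the take of 1.00 to a neighbour charged with 0.850 equiv of second substrate, holding the rest:

roof = 0.850

That neighbour holds 85.0% target and 15.0% starting material at 25.0 min, with second substrate at 0% of its charge.

All runs were generated by integration with constants of no real substance; noise was put on by code.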